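**Plan**
- Cuts: the C6 carbonyl and the C3=C3a double bond of the quinone methide are traced back to a C6 methyl ether and a tertiary C3 carbinol. The lactone ring is then opened at O1–C7a and C3–C3a together, which leaves a benzyne and a 4-oxygenated phenylglyoxylate. The C4–phenyl and C7–phenyl bonds are cut last.
- Enabling feature (benzofuran numbering): in ring A (C3a, C4, C5, C6, C7, C7a), C4 and C7 both carry phenyl and C5 and C6 both carry oxygen. A mirror line therefore bisects C3a–C7a and C5–C6, and the two ends of an aryne triple bond at C3a–C7a are equivalent.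
- Forward: ring A is bought as veratrole. It receives both phenyl rings by cross-coupling, then OH, Br, SiMe3 and OTf at its last two carbons. Ring B, the five-membered lactone, is the only ring closed, and it forms in the aryne annulation.
- Endgame: acid frees the 4'-phenol and removes water to give a quinone methide. Chloride then removes only the O6 methyl group, because C6 is para to C3a and so conjugated with the dienone carbonyl; the O5 methyl group is meta and stays.
- Stereochemistry: the target has no stereocentre and no free double-bond geometry. The one stereocentre on the way, C3 of the carbinol, is racemic and is erased on dehydration.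

Key step: step 9

Assumption: the target is handled as the 6-oxo/4'-hydroxy tautomer written in its SMILES, and acidification of its delocalised lithium salt is taken to deliver this tautomer.

**Step 1**
Reactants: 1 veratrole
Product: 3 1,4-dibromo-2,3-dimethoxybenzene, via 3,6-dilithioveratrole 2 (not isolated)
Conditions: n-BuLi (3 equiv), TMEDA, Et2O, 0 °C to rt; BrCH2CH2Br, –78 °C to rt
Reagents that add atoms: n-butyllithium [Li]CCCC (lithium of 2); 1,2-dibromoethane BrCCBr (bromine of 3)
Why: Twofold directed ortho-metalation, in which each methoxy group steers one lithiation to its free ortho carbon (the same dilithiation that gives 2,3-dimethoxyterephthalic acid with CO2), followed by bromine transfer from 1,2-dibromoethane to both C–Li bonds.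

**Step 2**
Reactants: 3 1,4-dibromo-2,3-dimethoxybenzene; 4 phenylboronic acid
Product: 5 2,3-dimethoxy-1,4-diphenylbenzene
Conditions: 4 (2.5 equiv), Pd(PPh3)4 (cat.), K2CO3, toluene/EtOH/H2O, 90 °C
Reagents that add atoms: none
Why: Twofold Suzuki–Miyaura coupling of two unhindered aryl bromides under standard zerovalent palladium catalysis, to which the methyl ethers are inert.

**Step 3**
Reactants: 5 2,3-dimethoxy-1,4-diphenylbenzene
Product: 6 1-bromo-3,4-dimethoxy-2,5-diphenylbenzene
Conditions: NBS (1 equiv), MeCN, 0 °C to rt, dark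
Reagents that add atoms: N-bromosuccinimide O=C1CCC(=O)N1Br
Why: Electrophilic aromatic bromination at one of the two equivalent free carbons of the central ring, each of which is para to a methoxy group and more electron-rich than the outer phenyl rings, while the first bromine slows a second substitution.

**Step 4**
Reactants: 6 1-bromo-3,4-dimethoxy-2,5-diphenylbenzene
Product: 9 3,4-dimethoxy-2,5-diphenylphenol, via aryllithium 7 (not isolated), via lithium aryltrimethoxyborate 8 (not isolated)
Conditions: n-BuLi, THF, –78 °C; B(OMe)3, –78 °C to rt; 30% aq H2O2, 0 °C to rt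
Reagents that add atoms: n-butyllithium [Li]CCCC (lithium of 7); trimethyl borate COB(OC)OC (boron and methoxy groups of 8); hydrogen peroxide OO (oxygen of 9)
Why: Bromine–lithium exchange, borylation and peroxide-induced 1,2-shift of the aryl group from boron to oxygen form the standard aryl bromide to phenol sequence, and no neighbouring halogen is present that could eliminate.

**Step 5**
Reactants: 9 3,4-dimethoxy-2,5-diphenylphenol
Product: 10 2-bromo-4,5-dimethoxy-3,6-diphenylphenol
Conditions: NBS (1 equiv), dry CH2Cl2, –40 °C to 0 °C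
Reagents that add atoms: N-bromosuccinimide O=C1CCC(=O)N1Br
Why: Electrophilic bromination ortho to a free phenol at the only open carbon of the ring, with low temperature and exclusion of water holding back oxidation of the 4-methoxyphenol unit.

**Step 6**
Reactants: 10 2-bromo-4,5-dimethoxy-3,6-diphenylphenol
Product: 13 4,5-dimethoxy-3,6-diphenyl-2-(trimethylsilyl)phenyl trifluoromethanesulfonate, via trimethylsilyl ether 11 (not isolated), via lithium 2-silylphenoxide 12 (not isolated)
Conditions: HMDS, THF, reflux, evaporate; n-BuLi, THF, –78 °C; Tf2O, –78 °C to rt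
Reagents that add atoms: hexamethyldisilazane C[Si](C)(C)N[Si](C)(C)C; n-butyllithium [Li]CCCC (lithium of 12); triflic anhydride O=S(=O)(C(F)(F)F)OS(=O)(=O)C(F)(F)F
Why: O-silylation, bromine–lithium exchange with retro-Brook 1,3-shift of silicon from oxygen to carbon, and O-triflation of the resulting phenoxide make up the standard one-flask conversion of an o-bromophenol into an o-silylaryl triflate.

**Step 7**
Reactants: 14 1-bromo-4-tert-butoxybenzene; 15 diethyl oxalate
Product: 17 ethyl 2-(4-tert-butoxyphenyl)-2-oxoacetate, via 4-tert-butoxyphenylmagnesium bromide 16 (not isolated)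
Conditions: Mg, THF, reflux; added to 15 (2 equiv), THF, –78 °C; sat. aq NH4Cl
Reagents that add atoms: magnesium [Mg] (magnesium of 16)
Why: Grignard monoacylation by inverse addition to excess diethyl oxalate at low temperature, where the first adduct persists until the quench so that no second addition occurs, and the aryl tert-butyl ether is inert to the organometallic.

**Step 8**
Reactants: 17 ethyl 2-(4-tert-butoxyphenyl)-2-oxoacetate
Product: 18 cesium 2-(4-tert-butoxyphenyl)-2-oxoacetate
Conditions: CsOH·H2O (1.0 equiv), THF/H2O, 0 °C; freeze-dry, toluene azeotrope, high vacuum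
Reagents that add atoms: cesium hydroxide [Cs+].[OH-]
Why: Saponification of a highly activated alpha-keto ester with exactly one equivalent of CsOH gives the dry cesium carboxylate directly and leaves no free hydroxide that could compete for the aryne.

**Step 9**
Reactants: 13 4,5-dimethoxy-3,6-diphenyl-2-(trimethylsilyl)phenyl trifluoromethanesulfonate; 18 cesium 2-(4-tert-butoxyphenyl)-2-oxoacetate
Product: 21 racemic 3-(4-tert-butoxyphenyl)-3-hydroxy-5,6-dimethoxy-4,7-diphenylbenzofuran-2(3H)-one, via 4,5-dimethoxy-3,6-diphenylbenzyne 19 (not isolated), via cesium alkoxide of the lactone 20 (not isolated)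
Conditions: CsF (4 equiv), dry THF, 65 °C, 13 added slowly to 18 (1.5 equiv); AcOH quench
Reagents that add atoms: none
Why: Proposed new method: fluoride attacks silicon in 13 and triflate leaves to give aryne 19; a carboxylate oxygen of 18 adds to one aryne carbon (O1–C7a), and the aryl anion left at C3a adds to the adjacent ketone carbon (C3–C3a) to give alkoxide 20, which acetic acid protonates to 21. The closest known reaction types are the O-arylation of carboxylates by arynes, the tandem addition and acyl capture of arynes with salicylates that leads to xanthones, and the formal insertion of arynes into the C–O bond of carboxylic acids, all of which run through the same o-(acyloxy)aryl anion. The one ring closed is the five-membered lactone (O1, C2, C3, C3a, C7a), formed by 5-exo-trig attack on the ketone C=O. Nothing controls the new C3 stereocentre, so 21 is racemic, which is harmless because C3 becomes sp2 in step 10. No regiocontrol is needed because the mirror line of ring A makes the two aryne carbons equivalent; the ketone is preferred over the ester carbonyl because a five-membered closure beats a four-membered one and because a non-enolisable aryl ketone next to an acyl group is the stronger electrophile, and a stray attack at the ester carbonyl could still be corrected by a benzilic-type shift. Premature protonation of the aryl anion is held back by dry THF in place of acetonitrile, and slow addition of 13 to excess 18 keeps the hindered alkoxide 20 from competing for the aryne.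

**Step 10**
Reactants: 21 racemic 3-(4-tert-butoxyphenyl)-3-hydroxy-5,6-dimethoxy-4,7-diphenylbenzofuran-2(3H)-one
Product: 23 5,6-dimethoxy-3-(4-oxocyclohexa-2,5-dien-1-ylidene)-4,7-diphenylbenzofuran-2(3H)-one, via phenolic carbinol 22 (not isolated)
Conditions: TFA/CH2Cl2 (1:4), 0 °C to rt; concentrate from toluene
Reagents that add atoms: none
Why: Acidolysis of the aryl tert-butyl ether (E1 loss of isobutene) followed by acid-catalysed dehydration of the 4-hydroxybenzylic tertiary carbinol, the carbinol-to-fuchsone reaction type, under conditions that leave methyl ethers and lactone intact, and ring strain prevents the C3 cation from closing onto the C4 phenyl ring.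

**Step 11**
Reactants: 23 5,6-dimethoxy-3-(4-oxocyclohexa-2,5-dien-1-ylidene)-4,7-diphenylbenzofuran-2(3H)-one
Product: 25 3-(4-hydroxyphenyl)-5-methoxy-4,7-diphenylbenzofuran-2,6-dione (target), via lithium phenoxide 24 (not isolated)
Conditions: LiCl (5 equiv), DMF, 120 °C, argon; 1 M HCl
Reagents that add atoms: lithium chloride [Li+].[Cl-] (lithium of 24)
Why: Halide-induced SN2 demethylation of an aryl methyl ether para to a conjugated acceptor, known for ethers para to carbonyl or nitro groups, which removes only the O6 methyl group because O6 leaves as the delocalised anion 24, whereas O5 is meta and unconjugated and the anionic product resists a second cleavage.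

**Compound list**
1 | veratrole (1,2-dimethoxybenzene) | COc1ccccc1OC | starting material
2 | 3,6-dilithioveratrole | COc1c([Li])ccc([Li])c1OC | intermediate
3 | 1,4-dibromo-2,3-dimethoxybenzene | COc1c(Br)ccc(Br)c1OC | intermediate
4 | phenylboronic acid | OB(O)c1ccccc1 | starting material
5 | 2,3-dimethoxy-1,4-diphenylbenzene | COc1c(OC)c(-c2ccccc2)ccc1-c1ccccc1 | intermediate
6 | 1-bromo-3,4-dimethoxy-2,5-diphenylbenzene | COc1c(OC)c(-c2ccccc2)c(Br)cc1-c1ccccc1 | intermediate
7 | (3,4-dimethoxy-2,5-diphenylphenyl)lithium | COc1c(OC)c(-c2ccccc2)c([Li])cc1-c1ccccc1 | intermediate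
8 | lithium (3,4-dimethoxy-2,5-diphenylphenyl)trimethoxyborate | [Li+].COc1c(OC)c(-c2ccccc2)c(cc1-c1ccccc1)[B-](OC)(OC)OC | intermediate
9 | 3,4-dimethoxy-2,5-diphenylphenol | COc1c(OC)c(-c2ccccc2)c(O)cc1-c1ccccc1 | intermediate
10 | 2-bromo-4,5-dimethoxy-3,6-diphenylphenol | COc1c(OC)c(-c2ccccc2)c(O)c(Br)c1-c1ccccc1 | intermediate
11 | (2-bromo-4,5-dimethoxy-3,6-diphenylphenoxy)trimethylsilane | COc1c(OC)c(-c2ccccc2)c(O[Si](C)(C)C)c(Br)c1-c1ccccc1 | intermediate
12 | lithium 4,5-dimethoxy-3,6-diphenyl-2-(trimethylsilyl)phenoxide | [Li+].COc1c(OC)c(-c2ccccc2)c([O-])c([Si](C)(C)C)c1-c1ccccc1 | intermediate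
13 | 4,5-dimethoxy-3,6-diphenyl-2-(trimethylsilyl)phenyl trifluoromethanesulfonate | COc1c(OC)c(-c2ccccc2)c(OS(=O)(=O)C(F)(F)F)c([Si](C)(C)C)c1-c1ccccc1 | intermediate
14 | 1-bromo-4-tert-butoxybenzene | CC(C)(C)Oc1ccc(Br)cc1 | starting material
15 | diethyl oxalate | CCOC(=O)C(=O)OCC | starting material
16 | 4-tert-butoxyphenylmagnesium bromide | CC(C)(C)Oc1ccc([Mg]Br)cc1 | intermediate
17 | ethyl 2-(4-tert-butoxyphenyl)-2-oxoacetate | CCOC(=O)C(=O)c1ccc(OC(C)(C)C)cc1 | intermediate
18 | cesium 2-(4-tert-butoxyphenyl)-2-oxoacetate | [Cs+].[O-]C(=O)C(=O)c1ccc(OC(C)(C)C)cc1 | intermediate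
19 | 4,5-dimethoxy-3,6-diphenylbenzyne | COC1=C(c2ccccc2)C#CC(c2ccccc2)=C1OC | intermediate
20 | cesium alkoxide of 21 (racemic) | [Cs+].[O-]C1(c2ccc(OC(C)(C)C)cc2)C(=O)Oc2c(-c3ccccc3)c(OC)c(OC)c(-c3ccccc3)c21 | intermediate
21 | racemic 3-(4-tert-butoxyphenyl)-3-hydroxy-5,6-dimethoxy-4,7-diphenylbenzofuran-2(3H)-one | CC(C)(C)Oc1ccc(cc1)C1(O)C(=O)Oc2c(-c3ccccc3)c(OC)c(OC)c(-c3ccccc3)c21 | intermediate
22 | racemic 3-hydroxy-3-(4-hydroxyphenyl)-5,6-dimethoxy-4,7-diphenylbenzofuran-2(3H)-one | Oc1ccc(cc1)C1(O)C(=O)Oc2c(-c3ccccc3)c(OC)c(OC)c(-c3ccccc3)c21 | intermediate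
23 | 5,6-dimethoxy-3-(4-oxocyclohexa-2,5-dien-1-ylidene)-4,7-diphenylbenzofuran-2(3H)-one | COc1c(OC)c(-c2ccccc2)c3c(OC(=O)C3=C4C=CC(=O)C=C4)c1-c1ccccc1 | intermediate
24 | lithium 4-(5-methoxy-2,6-dioxo-4,7-diphenyl-2,6-dihydrobenzofuran-3-yl)phenoxide | [Li+].[O-]c1ccc(cc1)C1=C2C(c3ccccc3)=C(OC)C(=O)C(c3ccccc3)=C2OC1=O | intermediate
25 | 3-(4-hydroxyphenyl)-5-methoxy-4,7-diphenylbenzofuran-2,6-dione | COC1=C(c2ccccc2)C2=C(c3ccc(O)cc3)C(=O)OC2=C(c2ccccc2)C1=O | target

**Step count**
Total step count: 11.
Longest linear sequence: 9 (steps 1 to 6, then 9 to 11).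

**Steps most likely to fail**

*Step 9.* The weakly nucleophilic keto-carboxylate may add only slowly to an aryne flanked by phenyl on both sides. The aryl anion may also be protonated before it reaches the ketone. The fallback sets out from 9 and uses known chemistry only.
- Acid-catalysed condensation of 9 with commercial 4-hydroxymandelic acid (p-TsOH, 1,2-dichloroethane, reflux with removal of water) should give racemic 3-(4-hydroxyphenyl)-5,6-dimethoxy-4,7-diphenylbenzofuran-2(3H)-one F1. This is a Friedel–Crafts alkylation at the only free ring carbon followed by lactonisation, the standard entry to 3-arylbenzofuranones.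
- Dehydrogenation with DDQ (dioxane, rt), the usual oxidation of a 4-hydroxydiarylmethane to its quinone methide, comes back to the route at 23.

*Step 11.* Demethylation may be too slow at temperatures the quinone methide tolerates, or prolonged heating may erode the selectivity between the two methyl ethers. The fallback sets out from 23.
- BBr3 (CH2Cl2, –78 °C to rt) should cleave both ethers to 5-hydroxy-3-(4-hydroxyphenyl)-4,7-diphenylbenzofuran-2,6-dione F2.
- TIPSCl and imidazole (CH2Cl2, 0 °C) should silylate the exposed 4'-hydroxyl rather than the 5-hydroxyl, which is wedged between the C4 phenyl ring and the C6 carbonyl. This gives 5-hydroxy-4,7-diphenyl-3-[4-(triisopropylsilyloxy)phenyl]benzofuran-2,6-dione F3.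
- The one remaining acidic hydroxyl is methylated with TMSCHN2 (toluene/MeOH, 0 °C) to 5-methoxy-4,7-diphenyl-3-[4-(triisopropylsilyloxy)phenyl]benzofuran-2,6-dione F4.
- HF·pyridine (THF, 0 °C) comes back to the route at 25.

*Step 6.* Silyl migration to a carbon crowded by phenyl and oxygen may stall, silicon may be lost by protonation, or the doubly flanked phenoxide may triflate poorly. The fallback sets out from 9, bypasses step 5 as well, and puts silicon in by C–H lithiation.
- ClC(O)NEt2 and NaH (THF) should give 3,4-dimethoxy-2,5-diphenylphenyl diethylcarbamate F5.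
- Directed ortho-metalation with s-BuLi/TMEDA (THF, –78 °C) with TMSCl present should give 4,5-dimethoxy-3,6-diphenyl-2-(trimethylsilyl)phenyl diethylcarbamate F6.
- LiAlH4 (THF, 0 °C to rt) releases 4,5-dimethoxy-3,6-diphenyl-2-(trimethylsilyl)phenol F7.
- Tf2O and pyridine (CH2Cl2, 0 °C) come back to the route at 13.

**Further compounds**
F1 | step 9 | racemic 3-(4-hydroxyphenyl)-5,6-dimethoxy-4,7-diphenylbenzofuran-2(3H)-one | O=C1Oc2c(-c3ccccc3)c(OC)c(OC)c(-c3ccccc3)c2C1c1ccc(O)cc1
F2 | step 11 | 5-hydroxy-3-(4-hydroxyphenyl)-4,7-diphenylbenzofuran-2,6-dione | OC1=C(c2ccccc2)C2=C(c3ccc(O)cc3)C(=O)OC2=C(c2ccccc2)C1=O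
F3 | step 11 | 5-hydroxy-4,7-diphenyl-3-[4-(triisopropylsilyloxy)phenyl]benzofuran-2,6-dione | CC(C)[Si](C(C)C)(C(C)C)Oc1ccc(cc1)C1=C2C(c3ccccc3)=C(O)C(=O)C(c3ccccc3)=C2OC1=O
F4 | step 11 | 5-methoxy-4,7-diphenyl-3-[4-(triisopropylsilyloxy)phenyl]benzofuran-2,6-dione | CC(C)[Si](C(C)C)(C(C)C)Oc1ccc(cc1)C1=C2C(c3ccccc3)=C(OC)C(=O)C(c3ccccc3)=C2OC1=O
F5 | step 6 | 3,4-dimethoxy-2,5-diphenylphenyl diethylcarbamate | CCN(CC)C(=O)Oc1cc(-c2ccccc2)c(OC)c(OC)c1-c1ccccc1
F6 | step 6 | 4,5-dimethoxy-3,6-diphenyl-2-(trimethylsilyl)phenyl diethylcarbamate | CCN(CC)C(=O)Oc1c([Si](C)(C)C)c(-c2ccccc2)c(OC)c(OC)c1-c1ccccc1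
F7 | step 6 | 4,5-dimethoxy-3,6-diphenyl-2-(trimethylsilyl)phenol | COc1c(OC)c(-c2ccccc2)c(O)c([Si](C)(C)C)c1-c1ccccc1
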